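**Plan**

- Target: 7-hydroxy-5,6,8-trimethoxy-2-(3,4-dimethoxyphenyl)-4H-chromen-4-one (flavone numbering). It has no stereocentre; the one carbinol centre of the cyclobutenone precursor is racemic and disappears on aromatisation.
- Enabling feature: every free carbon of ring A carries oxygen, with the oxygens on C5 and C8 para (a hydroquinone) and those on C6 and C7 vicinal. A squarate-derived 4-hydroxycyclobutenone delivers exactly this pattern.
- Cuts, in order: the methyl–oxygen bonds at C5 and C8 and the tert-butyl mask on the C7 oxygen; C8–C8a (6π closure of a dienylketene); C4a–C5 (pyranonyl Grignard plus tert-butyl methyl squarate); O1–C8a and C2–C3 of ring C.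
- Forward: ring C, carrying ring B, is built first as a 5-iodo-2-aryl-4-pyranone from an already iodinated methoxybutenone, so the iodine position is fixed by construction rather than by a selective halogenation. The squarate is then attached and ring A is closed last by thermolysis.
- Finish: double O-methylation of the hydroquinone, then acid removal of the tert-butyl group.

Key step: step 7

Remark: the monocyclic intermediates are numbered as 4H-pyran-4-ones (O1, aryl on C2, iodine or metal on C5); pyranone C5 and C6 become flavone C4a and C8a.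

**Route**

Step 1
Reactants: 1 (E)-4-methoxybut-3-en-2-one
Product: 2 (Z)-3-iodo-4-methoxybut-3-en-2-one
Conditions: I2, pyridine, CH2Cl2, 0 °C to rt
Reagents that add atoms: iodine, II
Why: Iodine attacks the nucleophilic α-carbon of the β-alkoxy enone and pyridine removes the vinylic proton (the standard I2–pyridine α-iodination of vinylogous esters), which places the halogen on the future pyranone C5 before the ring exists; the alkene geometry is of no consequence because that carbon becomes sp3 during step 3.

Step 2
Reactants: 2 (Z)-3-iodo-4-methoxybut-3-en-2-one; 3 3,4-dimethoxybenzoyl chloride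
Product: 5 (Z)-1-(3,4-dimethoxyphenyl)-4-iodo-5-methoxypent-4-ene-1,3-dione, via lithium dienolate 4 (not isolated)
Conditions: LiN(SiMe3)2 (2 equiv), 2 (2 equiv), THF, −78 °C; then 3 (1 equiv), −78 °C; cold 1 M HCl
Reagents that add atoms: none
Why: Kinetic deprotonation of the methyl ketone gives the lithium dienolate, whose Claisen-type C-acylation by the aroyl chloride forms the future C2–C3 bond of ring C, the second equivalent of enolate taking up the acidic 1,3-diketone proton while the vinyl iodide is inert to the hindered silylamide.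

Step 3
Reactants: 5 (Z)-1-(3,4-dimethoxyphenyl)-4-iodo-5-methoxypent-4-ene-1,3-dione
Product: 6 2-(3,4-dimethoxyphenyl)-5-iodo-4H-pyran-4-one
Conditions: CF3CO2H, CH2Cl2, rt
Reagents that add atoms: none
Why: Under acid the enol oxygen of the 1,3-diketone adds to the methoxy-bearing β-carbon of the enone and methanol is eliminated (conjugate addition–elimination, the usual cyclisation of such acylated methoxy enones to 4-pyranones), which closes ring C with iodine necessarily on C5.

Step 4
Reactants: 7 dimethyl squarate (3,4-dimethoxycyclobut-3-ene-1,2-dione)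
Product: 8 3-hydroxy-4-methoxycyclobut-3-ene-1,2-dione
Conditions: NaOH (1.0 equiv), THF–H2O, 0 °C; then HCl to pH 1
Reagents that add atoms: sodium hydroxide, [Na+].[OH-]
Why: Hydroxide adds to one vinylogous ester carbon and expels methoxide (addition–elimination saponification), and the delocalised mono-anion formed resists a second attack, so one equivalent of base should stop at the half-ester.

Step 5
Reactants: 8 3-hydroxy-4-methoxycyclobut-3-ene-1,2-dione
Product: 9 3-tert-butoxy-4-methoxycyclobut-3-ene-1,2-dione
Conditions: Cl3CC(=NH)O-t-Bu (2–3 equiv), CH2Cl2–cyclohexane, rt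
Reagents that add atoms: tert-butyl 2,2,2-trichloroacetimidate, CC(C)(C)OC(=N)C(Cl)(Cl)Cl
Why: The half-ester is a strong vinylogous acid that protonates the trichloroacetimidate and is O-alkylated by the resulting tert-butyl cation (imidate tert-butylation as used for tert-butyl esters), and both anion oxygens conjugated with the methoxy carbon lead to the same 1,2-dione.

Step 6
Reactants: 6 2-(3,4-dimethoxyphenyl)-5-iodo-4H-pyran-4-one; 9 3-tert-butoxy-4-methoxycyclobut-3-ene-1,2-dione
Product: 11 racemic 2-tert-butoxy-4-hydroxy-3-methoxy-4-[6-(3,4-dimethoxyphenyl)-4-oxo-4H-pyran-3-yl]cyclobut-2-en-1-one, via pyranonylmagnesium chloride 10 (not isolated)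
Conditions: i-PrMgCl·LiCl, THF, −78 °C; then 9, −78 °C; aq NH4Cl
Reagents that add atoms: none
Why: Iodine–magnesium exchange at the electron-poor α-iodo enone carbon is fast at low temperature, and the vinylmagnesium reagent then adds 1,2 to the squarate carbonyl next to the small methoxy-bearing carbon and remote from the bulky tert-butoxy group (standard addition of organometallics to squarate esters); the new carbinol stereocentre forms as a racemate and is erased in step 7.

Step 7
Reactants: 11 racemic 2-tert-butoxy-4-hydroxy-3-methoxy-4-[6-(3,4-dimethoxyphenyl)-4-oxo-4H-pyran-3-yl]cyclobut-2-en-1-one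
Product: 14 7-tert-butoxy-5,8-dihydroxy-6-methoxy-2-(3,4-dimethoxyphenyl)-4H-chromen-4-one, via (Z)-dienylketene 12 (not isolated), via cyclohexadienone 13 (not isolated)
Conditions: PhMe (degassed), 110 °C, Ar; crude product kept under Ar
Reagents that add atoms: none
Why: Heating cleaves the C1–C4 bond of the cyclobutenone by conrotatory 4π electrocyclic opening, and the donor hydroxyl rotates outward, so the pyranone ends up cis to the ketene in dienylketene 12. The ketene C=C, the enol C=C and the pyranone C5=C6 bond then form a 1,3,5-hexatriene whose thermal disrotatory 6π electrocyclisation joins the ketene carbon to pyranone C6, making the C8–C8a bond and closing ring A as the six-membered cyclohexadienone 13. Transfer of the C8a hydrogen to the C8 carbonyl oxygen (keto–enol tautomerisation) aromatises ring A and restores the pyranone, giving hydroquinone 14. The closest known reaction is the Moore ring expansion of 4-alkenyl- and 4-(hetero)aryl-4-hydroxycyclobutenones to hydroquinones; the pyranone C5=C6 bond is only weakly aromatic and should act as the alkenyl partner, the closure being pericyclic and so not dependent on the polarity of the oxygen-bearing C6. No stereocentre is created and the carbinol centre of 11 is lost. The step needs one direction of closure and survival of the tert-butyl ether: C6 is the only pyranone carbon that completes the triene (the other neighbour of C5 is the carbonyl carbon), outward rotation keeps the hydroxyl away from the ketene so that no furanone can form, and 110 °C under argon should lie below the point where the ether loses isobutene or the hydroquinone oxidises.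

Step 8
Reactants: 14 7-tert-butoxy-5,8-dihydroxy-6-methoxy-2-(3,4-dimethoxyphenyl)-4H-chromen-4-one
Product: 15 7-tert-butoxy-5,6,8-trimethoxy-2-(3,4-dimethoxyphenyl)-4H-chromen-4-one
Conditions: Me2SO4 (excess), K2CO3, acetone, reflux, Ar
Reagents that add atoms: dimethyl sulfate, COS(=O)(=O)OC
Why: Both phenols are alkylated by Williamson O-methylation, the hydrogen-bonded C5 hydroxyl needing the excess reagent and reflux, while the tert-butyl ether is inert to base.

Step 9
Reactants: 15 7-tert-butoxy-5,6,8-trimethoxy-2-(3,4-dimethoxyphenyl)-4H-chromen-4-one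
Product: 16 7-hydroxy-5,6,8-trimethoxy-2-(3,4-dimethoxyphenyl)-4H-chromen-4-one
Conditions: CF3CO2H, CH2Cl2, 0 °C to rt
Reagents that add atoms: none
Why: Trifluoroacetic acid ionises the aryl tert-butyl ether to the phenol and isobutene (unimolecular acidolysis), conditions that leave the five aryl methyl ethers and the flavone core untouched.

**Compound list**

1 | (E)-4-methoxybut-3-en-2-one | CO/C=C/C(C)=O | starting material
2 | (Z)-3-iodo-4-methoxybut-3-en-2-one | CC(=O)/C(I)=C/OC | intermediate
3 | 3,4-dimethoxybenzoyl chloride | COc1ccc(C(Cl)=O)cc1OC | starting material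
4 | lithium (Z)-3-iodo-4-methoxybuta-1,3-dien-2-olate (lithium dienolate of 2) | C=C(O[Li])/C(I)=C/OC | intermediate
5 | (Z)-1-(3,4-dimethoxyphenyl)-4-iodo-5-methoxypent-4-ene-1,3-dione | COc1ccc(C(=O)CC(=O)/C(I)=C/OC)cc1OC | intermediate
6 | 2-(3,4-dimethoxyphenyl)-5-iodo-4H-pyran-4-one | COc1ccc(-c2cc(=O)c(I)co2)cc1OC | intermediate
7 | dimethyl squarate (3,4-dimethoxycyclobut-3-ene-1,2-dione) | COC1=C(OC)C(=O)C1=O | starting material
8 | 3-hydroxy-4-methoxycyclobut-3-ene-1,2-dione | COC1=C(O)C(=O)C1=O | intermediate
9 | 3-tert-butoxy-4-methoxycyclobut-3-ene-1,2-dione | COC1=C(OC(C)(C)C)C(=O)C1=O | intermediate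
10 | [6-(3,4-dimethoxyphenyl)-4-oxo-4H-pyran-3-yl]magnesium chloride (LiCl complex) | COc1ccc(-c2cc(=O)c([Mg]Cl)co2)cc1OC | intermediate
11 | racemic 2-tert-butoxy-4-hydroxy-3-methoxy-4-[6-(3,4-dimethoxyphenyl)-4-oxo-4H-pyran-3-yl]cyclobut-2-en-1-one | O=C1C(OC(C)(C)C)=C(OC)C1(O)c1coc(-c2ccc(OC)c(OC)c2)cc1=O | intermediate
12 | (Z)-2-tert-butoxy-4-hydroxy-3-methoxy-4-[6-(3,4-dimethoxyphenyl)-4-oxo-4H-pyran-3-yl]buta-1,3-dien-1-one (dienylketene, pyranone cis to the ketene) | O=C=C(OC(C)(C)C)/C(OC)=C(/O)c1coc(-c2ccc(OC)c(OC)c2)cc1=O | intermediate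
13 | racemic 7-tert-butoxy-5-hydroxy-6-methoxy-2-(3,4-dimethoxyphenyl)-8aH-chromene-4,8-dione (ring A cyclohexadienone, sp3 C8a–H) | O=C1C(OC(C)(C)C)=C(OC)C(O)=C2C(=O)C=C(c3ccc(OC)c(OC)c3)OC21 | intermediate
14 | 7-tert-butoxy-5,8-dihydroxy-6-methoxy-2-(3,4-dimethoxyphenyl)-4H-chromen-4-one | COc1ccc(-c2cc(=O)c3c(O)c(OC)c(OC(C)(C)C)c(O)c3o2)cc1OC | intermediate
15 | 7-tert-butoxy-5,6,8-trimethoxy-2-(3,4-dimethoxyphenyl)-4H-chromen-4-one | COc1ccc(-c2cc(=O)c3c(OC)c(OC)c(OC(C)(C)C)c(OC)c3o2)cc1OC | intermediate
16 | 7-hydroxy-5,6,8-trimethoxy-2-(3,4-dimethoxyphenyl)-4H-chromen-4-one | COc1ccc(-c2cc(=O)c3c(OC)c(OC)c(O)c(OC)c3o2)cc1OC | target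

**Step count**

Total: 9 steps. Longest linear sequence: 7 steps (1, 2, 3, 6, 7, 8, 9); the squarate branch (steps 4 and 5) joins at step 6.

**Steps most likely to fail**

Step 7. A pyranone has not been used as the alkenyl partner in this ring expansion. The ketene may be consumed by adventitious nucleophiles before it closes onto the weakly aromatic C5=C6 bond. A minor inward rotation of the hydroxyl would let the carbinol oxygen lactonise the ketene. The free, acidic hydroquinone may also oxidise or promote loss of isobutene on prolonged heating. The fallback sets out from 11 and moves the ring expansion to the silyl ether. Me3SiCl and imidazole in DMF at 0 °C should give racemic 2-tert-butoxy-3-methoxy-4-(trimethylsilyloxy)-4-[6-(3,4-dimethoxyphenyl)-4-oxo-4H-pyran-3-yl]cyclobut-2-en-1-one F1. Thermolysis of 4-silyloxycyclobutenones is the established protected variant of the same reaction: the silyloxy group rotates outward, cannot lactonise, and tolerates xylene at 140 °C. It should give 7-tert-butoxy-8-hydroxy-6-methoxy-5-(trimethylsilyloxy)-2-(3,4-dimethoxyphenyl)-4H-chromen-4-one F2, a mono-protected hydroquinone far less prone to oxidation. Crude F2 with CsF and MeI in DMF should lose the aryl silyl group and be methylated on both oxygens in one flask, rejoining the route at 15.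

Step 6. The Grignard reagent may attack the squarate carbonyl next to the tert-butoxy carbon as well as the intended one, since steric steering is opposed by a small electronic bias; the magnesiated pyranone may also fragment by β-elimination if the exchange is slow. Poor site selectivity would carry the wrong C6/C7 pattern through the ring expansion. The fallback sets out from 6, uses a symmetrical squarate, and differentiates the C6 and C7 oxygens at the flavone stage through their different acidity.
- 3,4-Di-tert-butoxycyclobut-3-ene-1,2-dione F3, made from squaric acid and tert-butyl 2,2,2-trichloroacetimidate as in step 5, should take up reagent 10 to give racemic 2,3-di-tert-butoxy-4-hydroxy-4-[6-(3,4-dimethoxyphenyl)-4-oxo-4H-pyran-3-yl]cyclobut-2-en-1-one F4, with no regiochemical question.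
- Thermolysis as in step 7 should give 6,7-di-tert-butoxy-5,8-dihydroxy-2-(3,4-dimethoxyphenyl)-4H-chromen-4-one F5.
- Methylation as in step 8 should give 6,7-di-tert-butoxy-5,8-dimethoxy-2-(3,4-dimethoxyphenyl)-4H-chromen-4-one F6.
- CF3CO2H should give the catechol 6,7-dihydroxy-5,8-dimethoxy-2-(3,4-dimethoxyphenyl)-4H-chromen-4-one F7.
- One equivalent of benzyl bromide with K2CO3 in acetone should alkylate the more acidic C7 hydroxyl (para to the C4 carbonyl through C4a), giving 7-benzyloxy-6-hydroxy-5,8-dimethoxy-2-(3,4-dimethoxyphenyl)-4H-chromen-4-one F8.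
- MeI and K2CO3 should then give 7-benzyloxy-5,6,8-trimethoxy-2-(3,4-dimethoxyphenyl)-4H-chromen-4-one F9.
- Hydrogenolysis (H2, Pd/C, EtOAc) frees the C7 hydroxyl and arrives at 16.

Step 8. The tetra-oxygenated hydroquinone may be oxidised by traces of air under the basic conditions faster than the hydrogen-bonded C5 hydroxyl is alkylated, so that the methylation stalls at mixtures. The fallback sets out from 14 and makes the oxidation deliberate. Ag2O in CH2Cl2 should convert 14 into the stable, chromatographable 7-tert-butoxy-6-methoxy-2-(3,4-dimethoxyphenyl)-4H-chromene-4,5,8-trione F10. Reductive methylation in one flask (Na2S2O4, aqueous KOH, Bu4NBr, Me2SO4, THF, Ar) generates the hydroquinone dianion under reducing conditions and alkylates it, returning to the route at 15.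

**Further compounds**

F1 | step 7 | racemic 2-tert-butoxy-3-methoxy-4-(trimethylsilyloxy)-4-[6-(3,4-dimethoxyphenyl)-4-oxo-4H-pyran-3-yl]cyclobut-2-en-1-one | O=C1C(OC(C)(C)C)=C(OC)C1(O[Si](C)(C)C)c1coc(-c2ccc(OC)c(OC)c2)cc1=O
F2 | step 7 | 7-tert-butoxy-8-hydroxy-6-methoxy-5-(trimethylsilyloxy)-2-(3,4-dimethoxyphenyl)-4H-chromen-4-one | COc1ccc(-c2cc(=O)c3c(O[Si](C)(C)C)c(OC)c(OC(C)(C)C)c(O)c3o2)cc1OC
F3 | step 6 | 3,4-di-tert-butoxycyclobut-3-ene-1,2-dione | CC(C)(C)OC1=C(OC(C)(C)C)C(=O)C1=O
F4 | step 6 | racemic 2,3-di-tert-butoxy-4-hydroxy-4-[6-(3,4-dimethoxyphenyl)-4-oxo-4H-pyran-3-yl]cyclobut-2-en-1-one | O=C1C(OC(C)(C)C)=C(OC(C)(C)C)C1(O)c1coc(-c2ccc(OC)c(OC)c2)cc1=O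
F5 | step 6 | 6,7-di-tert-butoxy-5,8-dihydroxy-2-(3,4-dimethoxyphenyl)-4H-chromen-4-one | COc1ccc(-c2cc(=O)c3c(O)c(OC(C)(C)C)c(OC(C)(C)C)c(O)c3o2)cc1OC
F6 | step 6 | 6,7-di-tert-butoxy-5,8-dimethoxy-2-(3,4-dimethoxyphenyl)-4H-chromen-4-one | COc1ccc(-c2cc(=O)c3c(OC)c(OC(C)(C)C)c(OC(C)(C)C)c(OC)c3o2)cc1OC
F7 | step 6 | 6,7-dihydroxy-5,8-dimethoxy-2-(3,4-dimethoxyphenyl)-4H-chromen-4-one | COc1ccc(-c2cc(=O)c3c(OC)c(O)c(O)c(OC)c3o2)cc1OC
F8 | step 6 | 7-benzyloxy-6-hydroxy-5,8-dimethoxy-2-(3,4-dimethoxyphenyl)-4H-chromen-4-one | COc1ccc(-c2cc(=O)c3c(OC)c(O)c(OCc4ccccc4)c(OC)c3o2)cc1OC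
F9 | step 6 | 7-benzyloxy-5,6,8-trimethoxy-2-(3,4-dimethoxyphenyl)-4H-chromen-4-one | COc1ccc(-c2cc(=O)c3c(OC)c(OC)c(OCc4ccccc4)c(OC)c3o2)cc1OC
F10 | step 8 | 7-tert-butoxy-6-methoxy-2-(3,4-dimethoxyphenyl)-4H-chromene-4,5,8-trione | COc1ccc(-c2cc(=O)c3c(o2)C(=O)C(OC(C)(C)C)=C(OC)C3=O)cc1OC
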